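Readings and results were computed on assumed constants, noise included.

Time is where two readers of these runs part: their dispute is over summer at 80 min, not noon at 25 min.

| setting | gamma | beta | summer | noon |
|---|---|---|---|---|
| starting material | 0.10 M | 0.15 M | 0.20 M | 0.20 M |
| remark | run made earlier | run made earlier |  |  |
| time |  |  | 80 min | 25 min |

| run | time / min | starting material / % | open dimer / % | ring / % | side product / % |
|---|---|---|---|---|---|
| gamma | 4.00 | 95 | 4 | 4 | 0 |
| gamma | 8.00 | 85 | 2 | 13 | 5 |
| gamma | 12.0 | 87 | 1 | 12 | 4 |
| gamma | 15.0 | 78 | 0 | 16 | 3 |
| gamma | 20.0 | 78 | 1 | 20 | 2 |
| gamma | 25.0 | 70 | 2 | 18 | 9 |
| gamma | 30.0 | 68 | 2 | 23 | 11 |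
| beta | 4.00 | 94 | 2 | 7 | 2 |
| beta | 8.00 | 90 | 1 | 11 | 2 |
| beta | 12.0 | 78 | 0 | 12 | 3 |
| beta | 15.0 | 80 | 1 | 15 | 3 |
| beta | 20.0 | 69 | 0 | 14 | 8 |
| beta | 25.0 | 69 | 2 | 21 | 11 |
| beta | 30.0 | 61 | 1 | 18 | 16 |

(standard deviation of a reading: 2 percentage points)

- percent here means starting material units held: one open dimer or side product counts as two
- the earlier runs were read with a standard deviation of 2 percentage points

1. which of these there is most of at the end, counted by the starting material in it, summer (starting material / open dimer / side product / ring)
2. which of these there is most of at the end, counted by the starting material in it, noon (starting material / open dimer / side product / ring)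
3. final amount of the leader among these, as a percentage of the starting material charged, in summer
4. final amount of the leader among these, as a percentage of the starting material charged, in noon

The first reader, who made the forecast, treats ring as first order and says of the way to side product: “this path looks second order in starting material”. So the forecast gives summer to ring at 37%, with side product at 31%, and noon to starting material at 64%.

The second reader says side product is ring met by starting material. Look at the beta run: between 15.0 min and 30.0 min side product reads 3%, then 16%, a factor of 5.33, while starting material falls.

On that view, the side product reading divided by two is ring eaten. Set against ring formed, that gives the share eaten; the mean ring, taken as the last ring reading over two, divided by that share gives 0.0596 M from gamma and 0.0439 M from beta, both with the scatter of the readings. Their mean, 0.0517 M, is the ring ceiling, the ring concentration at which starting material eats ring as fast as it forms it, a steady-state level. Both rates carry starting material, so on this view the ceiling stays put as starting material falls.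

At 0.20 M the ceiling is 25.9% of the charge, less than the forecast's ring. So for summer the second reader moves 11 points from ring onto the forecast's side product and names side product the leader.

Summer ends with side product at 49.7% and ring at 22.6%; noon ends with starting material at 66.4%. After 800 min the summer flask holds 24.3% ring and 0% starting material. Noon is where the first reader's forecast held: the ring in noon, 15.5%, stands at 0.598 of the ceiling, and at that time ring is made 1.77 times as fast as it is used up, each step taken net.

    starting material → ring (k = 0.0110 min⁻¹)
    2 starting material → open dimer (k = 0.00490 M⁻¹ min⁻¹)
    starting material + ring → side product (k = 0.200 M⁻¹ min⁻¹)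

For a neighbour flask, noon with 0.50 M of starting material, the ceiling gives 10.3% of the charge. That flask holds 9.45% ring after 25.0 min.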